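The data were generated by integration for an exercise; scatter was added.

Set larch against maple: halve the catalyst and the target at 12 h falls from 42.9% to 30.9%, a smaller drop than the catalyst's.

| setting | larch | alder | elm | maple | amber | green | violet | ochre |
|---|---|---|---|---|---|---|---|---|
| substrate | 0.40 M | 0.56 M | 0.88 M | 0.40 M | 0.40 M | 0.40 M | 0.40 M (fed, over 8.0 h) | 0.40 M |
| partner | 0.48 M | 0.48 M | 0.48 M | 0.48 M | 0.480 M (fed, over 2.0 h) | 0.480 M | 0.480 M | 0.480 M (fed, over 8.0 h) |
| free catalyst | 2 mM | 2 mM | 2 mM | 1 mM | 2.0 mM | 2.0 mM | 2.0 mM | 2.0 mM |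
| remark | run made earlier | run made earlier | run made earlier | run made earlier | all else is in the flask from the start; the feed brings no volume worth counting | everything together at the start | all else is in the flask from the start; the feed brings no volume worth counting | all else is in the flask from the start; the feed brings no volume worth counting |
| time |  |  |  |  | 12 h | 12 h | 12 h | 12 h |

| run | time / h | target / % | substrate / % |
|---|---|---|---|
| larch | 2.00 | 16.8 | 82.4 |
| larch | 4.00 | 26.2 | 74.1 |
| larch | 6.00 | 30.8 | 69.0 |
| larch | 8.00 | 35.4 | 62.9 |
| larch | 10.0 | 39.5 | 59.4 |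
| larch | 12.0 | 42.9 | 55.2 |
| alder | 1.00 | 10.4 | 91.8 |
| alder | 1.50 | 10.6 | 87.4 |
| alder | 2.50 | 15.6 | 84.7 |
| alder | 4.00 | 20.3 | 79.0 |
| alder | 8.00 | 30.1 | 68.5 |
| alder | 12.0 | 38.6 | 61.1 |
| elm | 1.00 | 5.1 | 93.1 |
| elm | 1.50 | 8.7 | 92.1 |
| elm | 2.50 | 12.3 | 86.8 |
| elm | 4.00 | 14.3 | 83.6 |
| elm | 8.00 | 22.2 | 76.3 |
| elm | 12.0 | 27.6 | 73.4 |
| maple | 1.00 | 6.4 | 91.6 |
| maple | 2.00 | 10.5 | 89.6 |
| maple | 3.00 | 12.2 | 87.6 |
| maple | 6.00 | 19.3 | 78.9 |
| maple | 12.0 | 30.9 | 70.3 |

(readings scatter by 1 percentage point)



- which flask leads in amount of target, in percent of the substrate charged ("all alike" within 1.5 percentage points) (amber / green / violet / ochre / all alike)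
- how much target is there at the end, in percent of the substrate charged: amber
- how much target is there at the end, in percent of the substrate charged: green
- how much target is there at the end, in percent of the substrate charged: violet
- how much target is there at the end, in percent of the substrate charged: ochre

Divide the target made by the catalyst charged: larch reads 85.8, maple 124. Call this target per catalyst charged at 12 h the turnover count, the turnover number. Now raise [substrate] at fixed catalyst and partner: alder reads 108 and elm 121, so the count read in these runs climbs with [substrate].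

Reckon violet from this. Take the slope from larch to alder, 139 L mol⁻¹. Then set [substrate] at half the charge, its mean during the 8.0 h feed if little is consumed, and let that stand, roughly, for the whole 12 h. The count comes to about 57.9, which is 29.0% of the substrate charged. Green repeats larch.

The forecast differs on violet. It names green and gives amber 41%, green 43%, violet 36% and ochre 34%: “Feeding offers no gain, since inhibition depends on product, not on the reagent withheld.”

The flasks give amber 41.5%, green 44.2%, violet 23.8% and ochre 32.9%. Green leads, as forecast. Violet lands 12 percentage points under the forecast and also under my reckoning.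

    substrate + free catalyst ⇌ catalyst intermediate A (K = 5.80 L mol⁻¹, k = 48.0 L mol⁻¹ min⁻¹)
    partner + catalyst intermediate A → catalyst intermediate B (k = 2.40 L mol⁻¹ min⁻¹)
    2 free catalyst → spent catalyst (k = 2.70 L mol⁻¹ min⁻¹)
    catalyst intermediate B ⇌ free catalyst + target (K = 0.140 M, k = 6.80 min⁻¹)
    partner ⇌ dormant form (K = 1.90, k = 0.0240 min⁻¹)

Count again: green reaches 88.3, close to larch, and violet 47.6, with spent catalyst at 63.5% of the catalyst charged against 39.1% in green. A neighbour of green with 5.0 × 10⁻⁴ M of free catalyst counts 151, above maple, with spent catalyst at 14.4%. In green at 0.178 h, the forward rate of partner to dormant form stands at 8.4 times the rate of partner onto catalyst intermediate A. In green at 12.0 h, partner's half-life by that forward rate alone is 0.48 h, shorter than the 11 h by the step onto catalyst intermediate A.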